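## Structural features

The target is a flavan-3-ol. Benzene ring A is fused to the dihydropyran ring C (a chroman), the catechol ring B sits on C2, and C3 carries a secondary hydroxyl. A 3,4,5-trihydroxybenzoyl group is bound as an aryl ester to O7 of ring A, while O5 stays a free phenol. The only stereocentres are the neighbours C2 (R, bearing ring B and O1) and C3 (S, bearing OH), with their substituents trans. The phenolic ester is the most fragile bond, since bases and nucleophiles cleave it or pass the acyl group to other oxygens. The catechol, pyrogallol and ring A phenols are oxidised easily in air and base, and once the 4'-hydroxyl is free the benzylic C2–O1 bond can open and epimerise C2, so free phenols should appear only in a last, neutral step. The real difficulty is telling O7 from O5, which sit meta to each other on a phloroglucinol-type ring and cannot be distinguished on a finished flavan; the second difficulty is the trans-(2R,3S) pair. The key step uses the fact that O1, C2, C3, C4a and C8a of ring C are the five ring atoms of a 2-arylbenzofuran-3(2H)-one, which lacks only C4 between the carbonyl carbon and ring A. In that ketone the carbonyl hydrogen-bonds the peri hydroxyl (future O5), whereas the hydroxyl para to the acyl-bearing ring carbon (future O7) is the acidic, unchelated one and can take the galloyl group first.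

## Logic of the disconnections

**12 to 11.** The six O–CH2Ph bonds (O5, O3', O4' and the three gallate oxygens) are cut. All phenols are masked by one group that hydrogen removes under neutral conditions, so the oxidisable polyphenol exists only at the end. Every earlier compound is then a stable, chromatographable ether. The forward step must spare the aryl ester, the benzylic C2–O1 bond and both stereocentres.

**11 to 10.** The C3–H bond is removed and the configuration at C2 is given up. With a carbonyl at C3, C2 becomes configurationally mobile, so one reduction under dynamic conditions can set both centres. The gain is a racemic ketone without any stereochemical burden. The demand is a reductant that takes only the 2R ketone, places the hydroxyl trans to ring B, and is slower than the epimerisation at C2.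

**10 to 7 and 8 (through 9).** The bonds C3–C4 and C4–C4a are cut and C4 is excised, so ring C contracts to the five-membered ring of 7. The cut is made here because in the bicyclic ketone series the O5/O7 distinction is already built in. The gain is that ring A with correctly differentiated oxygens comes from a purchasable ring system. The demand is severe: the ring A carbon and not C2 must migrate, only one carbon may be inserted, and 8 must attack the carbonyl carbon and not the enol oxygen. The skeleton of 7 is kept. The only electronic correction is that the ester oxygen para to the migrating carbon is not a real donor, so the migration argument rests on the two ortho ether oxygens.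

**7 to 5 and 6.** The bond between C2 and ring B is cut. C2 is the α-carbon of the ketone and a natural nucleophile, and ring B arrives intact as the aryl bromide 6. This makes the assembly convergent and places the arylation directly before the key step, so the air-sensitive C2–H compound 7 is never stored. The demand is monoarylation under a base weak enough to leave the aryl ester untouched.

**5 to 4.** The O4–CH2Ph bond is cut. The peri oxygen must be capped so that it neither quenches the Lewis acid as a phenol nor is alkylated by 8, and the cap must fall off in the final hydrogenolysis. The demand is etherification of a hydrogen-bonded phenol without a free phenoxide that could trigger acyl transfer.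

**4 to 1 and 2 (through 3).** The ester bond between the galloyl carbonyl and O6 is cut. The acidity difference between the two hydroxyls of 1 lets the acyl group go to the future O7 at the outset with no protecting-group detour. The demand is one equivalent of acylating agent and an amine base, so that the chelated hydroxyl and the C2 methylene do not react.

## Other disconnections considered

**Alternative 1:** The cut detaches ring A from ring C at O1–C8a and C4–C4a, leaving a three-carbon piece that already holds C2 and C3. In the forward step CsF would release the aryne from the silyl triflate A1. The alkoxide of the anti aldol ester A2 would add to the aryne carbon meta to the benzyloxy group, and the aryl anion formed next to that group would close onto the ester carbonyl to give the chroman-4-one A3.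
- In its favour: both stereocentres come from an asymmetric anti-glycolate aldol reaction, which is more predictable than an enzyme screen, so here the alternative is the better. The sense of addition to a 3-alkoxyaryne is well precedented, again better than the unprecedented migration selectivity of step 4. Two ring bonds form in one convergent step, which equals the chosen plan.
- Against it: A3 has a C4 carbonyl that the target lacks, so a reduction and a benzylic deoxygenation under ionising acid must follow, which endangers the 4-methoxybenzyl ether and the C2–O1 bond. O7 is only marked, so unmasking and galloylation add steps. The O5/O7 problem is moved into the synthesis of A1, a benzene with three different oxygen substituents and a regiodefined silyl/triflate pair. The β-alkoxide of A2 may fragment by retro-aldol reaction, or the aryl anion may be protonated before it acylates.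
- Comparison: the alternative stands on firmer mechanistic ground for ring closure and stereochemistry, but it is at the wrong oxidation level at C4 and would be roughly twice as long. The chosen plan buys the differentiated ring A in one commercial compound and needs no redox correction.

**Alternative 2:** Only C4–C4a is cut; ring A stays attached through O1 as an aryl ether and C3–C4 is an epoxide. In the forward step the epoxy ether A4 would be dissolved in hexafluoroisopropanol, whose hydrogen bonding activates the epoxide. The ring A carbon ortho to O1 would attack the terminal epoxide carbon, releasing the C3 hydroxyl of A5.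
- In its favour: the reaction type is known, so no step is without precedent, which is better than the chosen plan. C2 and C3 are set beforehand by asymmetric epoxidation chemistry and neither is touched in the ring closure, also better. The product arrives at the alcohol oxidation level, saving the reduction.
- Against it: ring A of A4 has two non-equivalent carbons ortho to O1, and only the bulk of the triisopropylsilyl group steers closure to the carbon next to the benzyloxy group; the chosen plan fixes this by a covalent bond already present in 1. The C2–O1 bond of A4 is a benzylic aryl ether activated by ring B and may ionise in the strongly ionising solvent, eroding C2. Attack at the internal epoxide carbon would give a dihydrobenzofuran. After cyclisation the silyl ether must be cleaved and the 7-phenol acylated selectively beside the C3 alcohol. A4 itself needs an etherification with inversion at an electron-rich benzylic carbinol.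
- Comparison: lower mechanistic risk in the key step and better stereochemical certainty, but weaker control of the ring A regiochemistry and a clearly longer sequence.

**Alternative 3:** The cuts O1–C2 and C3–C4 divide ring C into an ortho-quinone methide (ring A plus C4) and a two-carbon enol derivative carrying ring B. In the forward step the salicyl alcohol A6 would lose water under a chiral phosphoric acid, and the quinone methide would combine as heterodiene with the (E)-enol carbonate A7 to give A8. The E geometry would become the trans relation and the catalyst would select the face.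
- In its favour: ring C and both stereocentres arise in one step, which is better than ring enlargement plus a separate reduction. A6 is symmetric about its hydroxymethyl axis, so either ortho hydroxyl can become O1 while O7 is the unique para oxygen acylated at the outset, which equals the regiochemical solution of the chosen plan. A8 needs only one hydrogenolysis, because the carbonate is benzyl-based; the whole route would be about five steps, equal to or shorter than the chosen one.
- Against it: an enol derivative normally bonds through its oxygen-free carbon to the methide carbon, which would put ring B on C3 and the carbonate on C2. The required orientation depends on the electron-rich styrene character outweighing the enol carbonate character, which is not assured. Enantiocontrol is asked of a quinone methide with a second free phenol and an aryl ester reacting with a weak nucleophile. A7 must be a single geometric isomer and is hydrolytically delicate. Acid may ionise the C2–O1 bond of A8 and equilibrate trans to cis.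
- Comparison: on step economy and convergence the alternative is the better. On mechanism both plans depend on a selectivity without direct precedent, but the chosen plan separates the skeleton-forming event from the stereochemical event, so each can be optimised or replaced on its own.

Key step: step 4

Remark on the chemistry: 1, 2, 6 and 8 (as a hexane solution) are taken as purchased; 7 is assumed to react in its keto form; the ketoreductase of step 5 is assumed to be found by screening a commercial enzyme panel.

## Route

Step 1
Reactants: 1 4,6-dihydroxybenzofuran-3(2H)-one; 2 3,4,5-tris(benzyloxy)benzoic acid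
Product: 4 4-hydroxy-3-oxo-2,3-dihydrobenzofuran-6-yl 3,4,5-tris(benzyloxy)benzoate, via 3,4,5-tris(benzyloxy)benzoyl chloride 3 (not isolated)
Conditions: 2, (COCl)2, cat. DMF, CH2Cl2, 0 °C to rt, evaporate; then 1, Et3N (1.05 equiv), THF, −20 to 0 °C
Reagents that add atoms: oxalyl chloride, O=C(Cl)C(=O)Cl (supplies the chlorine of 3 only; no atom of it remains in 4)
Why: O-Acylation of a phenol with an acid chloride made in the flask by Vilsmeier-type activation of 2. The 6-OH of 1 is para to the carbonyl-bearing ring carbon and not hydrogen-bonded, so it is the more acidic phenol and the one deprotonated by one equivalent of Et3N; the 4-OH is held in a hydrogen bond to the C3 carbonyl and the C2 methylene is not deprotonated by an amine base.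

Step 2
Reactants: 4 4-hydroxy-3-oxo-2,3-dihydrobenzofuran-6-yl 3,4,5-tris(benzyloxy)benzoate
Product: 5 4-(benzyloxy)-3-oxo-2,3-dihydrobenzofuran-6-yl 3,4,5-tris(benzyloxy)benzoate
Conditions: BnOH, PPh3, DIAD, THF, 0 °C to rt
Reagents that add atoms: benzyl alcohol, OCc1ccccc1
Why: Mitsunobu etherification of the remaining phenol; the phenol is acidic enough as pronucleophile and the benzyloxyphosphonium ion is a reactive, unhindered electrophile. No carbonate base or long-lived phenoxide is present, so the aryl ester should be neither cleaved nor passed from O6 to O4.

Step 3
Reactants: 5 4-(benzyloxy)-3-oxo-2,3-dihydrobenzofuran-6-yl 3,4,5-tris(benzyloxy)benzoate; 6 4-bromo-1,2-bis(benzyloxy)benzene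
Product: 7 rac-4-(benzyloxy)-2-[3,4-bis(benzyloxy)phenyl]-3-oxo-2,3-dihydrobenzofuran-6-yl 3,4,5-tris(benzyloxy)benzoate
Conditions: Pd(OAc)2 (3 mol%), 2-dicyclohexylphosphino-2',4',6'-triisopropylbiphenyl (6 mol%), K3PO4 (2.5 equiv), toluene, 70 °C, Ar; then AcOH, degassed aq. NH4Cl
Reagents that add atoms: none
Why: Palladium-catalysed α-arylation of a ketone: oxidative addition of 6 to zerovalent palladium, binding of the potassium enolate of 5 and C–C reductive elimination. The α-aryloxy ketone is acidic enough for the weak, insoluble base K3PO4, which spares the aryl ester, and the bulky biaryl phosphine together with the lower reactivity of the more stabilised product enolate should hold the reaction at monoarylation. C2 is formed racemic and left so; 7 is quenched with acid and carried on without storage because its C2–H is prone to autoxidation.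

Step 4
Reactants: 7 rac-4-(benzyloxy)-2-[3,4-bis(benzyloxy)phenyl]-3-oxo-2,3-dihydrobenzofuran-6-yl 3,4,5-tris(benzyloxy)benzoate; 8 trimethylsilyldiazomethane
Product: 10 rac-5-(benzyloxy)-2-[3,4-bis(benzyloxy)phenyl]-3-oxochroman-7-yl 3,4,5-tris(benzyloxy)benzoate, via 4-(trimethylsilyl)chroman-3-one 9 (not isolated)
Conditions: 8 (2 M in hexanes, 1.5 equiv), Sc(OTf)3 (10 mol%), CH2Cl2, −78 to −20 °C; then 1 M HCl, THF, 0 °C
Reagents that add atoms: none
Why: Proposed new method: Sc(OTf)3, bound to the C3 carbonyl oxygen and the peri benzyloxy oxygen of 7, should activate the ketone for attack by the diazo carbon of 8; the resulting scandium alkoxide carries a β-diazonium group, and loss of N2 is coupled to a 1,2-shift of the ring A carbon from C3 to the new carbon, so that the bond made in the addition becomes C3–C4 and the shift makes C4–C4a. The closest known reaction type is the Lewis acid-promoted diazoalkane homologation of ketones (Tiffeneau–Demjanov type), established for cycloalkanones and for benzo-fused ketones such as 1-indanones, which give 2-tetralones, but not for a benzofuran-3(2H)-one. Ring C is closed not by a cyclisation but by ring enlargement: the five-membered O1–C2–C3–C3a–C7a ring takes up one carbon through a 1,2-aryl shift and becomes the six-membered pyran ring. No stereocentre is created, and C2 stays racemic and mobile, as step 5 requires. The first selectivity needed is migration of the ring A carbon and not of C2: the aryl carbon can migrate through a bridged, phenonium-like transition state stabilised by its two ortho ether oxygens, whereas C2 carries the inductively withdrawing O1, whose lone pair is engaged with ring A, and is the more hindered carbon. The second is a single insertion: the ketone leaves as the α-silyl ketone 9 or its silyl enol ether, which is too hindered or no longer electrophilic enough to take up a second carbon. The third is attack on the carbonyl carbon of the keto form and not O-alkylation of the enol tautomer: the keto form is favoured because the carbonyl is part of a vinylogous ester, and an aprotic solvent at low temperature without alcohol keeps 8 from acting as an alkylating agent. Dilute acid in the work-up then removes the silyl group from C4 and gives 10.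

Step 5
Reactants: 10 rac-5-(benzyloxy)-2-[3,4-bis(benzyloxy)phenyl]-3-oxochroman-7-yl 3,4,5-tris(benzyloxy)benzoate
Product: 11 (2R,3S)-5-(benzyloxy)-2-[3,4-bis(benzyloxy)phenyl]-3-hydroxychroman-7-yl 3,4,5-tris(benzyloxy)benzoate
Conditions: trans-selective NADPH-dependent ketoreductase, NADP+ (cat.), i-PrOH, potassium phosphate buffer pH 8, DMSO co-solvent, 35 °C
Reagents that add atoms: none
Why: Biocatalytic dynamic kinetic resolution by ketone reduction: the enantiomers of 10 interconvert through the C2 enol in the mildly basic medium, the enzyme accepts the 2R ketone and transfers hydride from NADPH to the C3 face that leaves the new hydroxyl trans to ring B, which sets C3 as S and funnels the material into the (2R,3S) alcohol. Isopropanol regenerates the cofactor, and pH 8 at 35 °C should leave the aryl ester intact.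

Step 6
Reactants: 11 (2R,3S)-5-(benzyloxy)-2-[3,4-bis(benzyloxy)phenyl]-3-hydroxychroman-7-yl 3,4,5-tris(benzyloxy)benzoate
Product: 12 (2R,3S)-2-(3,4-dihydroxyphenyl)-3,5-dihydroxychroman-7-yl 3,4,5-trihydroxybenzoate
Conditions: H2 (1 atm), Pd(OH)2/C, THF/MeOH, rt; filtration under Ar
Reagents that add atoms: none
Why: Hydrogenolysis of six aryl benzyl ethers under neutral conditions; aryl benzyl ethers are cleaved much faster than the cyclic benzylic C2–O1 ether, and the aryl ester and both stereocentres are not affected. The free polyphenol appears only here and is isolated under inert gas.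

## Compound list

1 | 4,6-dihydroxybenzofuran-3(2H)-one | O=C1COc2cc(O)cc(O)c12 | starting material
2 | 3,4,5-tris(benzyloxy)benzoic acid | O=C(O)c1cc(OCc2ccccc2)c(OCc2ccccc2)c(OCc2ccccc2)c1 | starting material
3 | 3,4,5-tris(benzyloxy)benzoyl chloride | O=C(Cl)c1cc(OCc2ccccc2)c(OCc2ccccc2)c(OCc2ccccc2)c1 | intermediate
4 | 4-hydroxy-3-oxo-2,3-dihydrobenzofuran-6-yl 3,4,5-tris(benzyloxy)benzoate | O=C(Oc1cc(O)c2c(c1)OCC2=O)c1cc(OCc2ccccc2)c(OCc2ccccc2)c(OCc2ccccc2)c1 | intermediate
5 | 4-(benzyloxy)-3-oxo-2,3-dihydrobenzofuran-6-yl 3,4,5-tris(benzyloxy)benzoate | O=C(Oc1cc(OCc3ccccc3)c2c(c1)OCC2=O)c1cc(OCc2ccccc2)c(OCc2ccccc2)c(OCc2ccccc2)c1 | intermediate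
6 | 4-bromo-1,2-bis(benzyloxy)benzene | Brc1ccc(OCc2ccccc2)c(OCc2ccccc2)c1 | starting material
7 | rac-4-(benzyloxy)-2-[3,4-bis(benzyloxy)phenyl]-3-oxo-2,3-dihydrobenzofuran-6-yl 3,4,5-tris(benzyloxy)benzoate (C2 racemic and labile) | O=C(Oc1cc(OCc3ccccc3)c2c(c1)OC(c1ccc(OCc3ccccc3)c(OCc3ccccc3)c1)C2=O)c1cc(OCc2ccccc2)c(OCc2ccccc2)c(OCc2ccccc2)c1 | intermediate
8 | trimethylsilyldiazomethane | C[Si](C)(C)C=[N+]=[N-] | starting material
9 | 5-(benzyloxy)-2-[3,4-bis(benzyloxy)phenyl]-3-oxo-4-(trimethylsilyl)chroman-7-yl 3,4,5-tris(benzyloxy)benzoate (mixture of stereoisomers) | O=C(Oc1cc(OCc3ccccc3)c2c(c1)OC(c1ccc(OCc3ccccc3)c(OCc3ccccc3)c1)C(=O)C2[Si](C)(C)C)c1cc(OCc2ccccc2)c(OCc2ccccc2)c(OCc2ccccc2)c1 | intermediate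
10 | rac-5-(benzyloxy)-2-[3,4-bis(benzyloxy)phenyl]-3-oxochroman-7-yl 3,4,5-tris(benzyloxy)benzoate (C2 racemic and labile) | O=C(Oc1cc(OCc3ccccc3)c2c(c1)OC(c1ccc(OCc3ccccc3)c(OCc3ccccc3)c1)C(=O)C2)c1cc(OCc2ccccc2)c(OCc2ccccc2)c(OCc2ccccc2)c1 | intermediate
11 | (2R,3S)-5-(benzyloxy)-2-[3,4-bis(benzyloxy)phenyl]-3-hydroxychroman-7-yl 3,4,5-tris(benzyloxy)benzoate | O=C(Oc1cc(OCc3ccccc3)c2c(c1)O[C@H](c1ccc(OCc3ccccc3)c(OCc3ccccc3)c1)[C@@H](O)C2)c1cc(OCc2ccccc2)c(OCc2ccccc2)c(OCc2ccccc2)c1 | intermediate
12 | (2R,3S)-2-(3,4-dihydroxyphenyl)-3,5-dihydroxychroman-7-yl 3,4,5-trihydroxybenzoate | O=C(Oc1cc(O)c2c(c1)O[C@H](c1ccc(O)c(O)c1)[C@@H](O)C2)c1cc(O)c(O)c(O)c1 | target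

## Step count and least certain steps

Total: 6 steps (step 1 is a two-stage, one-flask operation). Longest linear sequence: 6 steps, from 1 to 12.

**Step 4 (key step, carries the label "Proposed new method:").** The most likely failures are alkylation of the oxygen of the aromatic enol tautomer by the diazo reagent, migration of C2 instead of the ring A carbon, or no addition at all to the hindered, electron-rich carbonyl. All three stem from the same cause: the substrate is an easily enolised vinylogous ester whose C2 is benzylic and oxygen-bearing. The fallback uses known chemistry, builds ring C by a different bond set and keeps the chelation logic for O5/O7. It sets out from 3 and returns at 10. Acid chloride 3 would acylate purchasable 2,4,6-trihydroxybenzaldehyde at its unchelated 4-OH (Et3N, THF, −20 °C) to give 4-formyl-3,5-dihydroxyphenyl 3,4,5-tris(benzyloxy)benzoate F1. Mitsunobu monobenzylation of one of the two equivalent chelated hydroxyls (BnOH, PPh3, DIAD) would give 3-(benzyloxy)-4-formyl-5-hydroxyphenyl 3,4,5-tris(benzyloxy)benzoate F2. A DABCO-catalysed oxa-Michael/Henry/dehydration cascade with purchasable (E)-1,2-bis(benzyloxy)-4-(2-nitrovinyl)benzene would close ring C as rac-5-(benzyloxy)-2-[3,4-bis(benzyloxy)phenyl]-3-nitro-2H-chromen-7-yl 3,4,5-tris(benzyloxy)benzoate F3. Reduction of the conjugated nitroalkene with iron powder in acetic acid and hydrolysis of the resulting oxime (Nef-type conversion) would give ketone 10.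

**Step 3.** The likely failure is transfer of the galloyl group from O6 to the enolate oxygen, or its loss, under the basic conditions; a second arylation and autoxidation of the product enolate are further risks. The fallback avoids a base-generated enolate altogether. It sets out from 5 and returns at 7. Treatment of 5 with TMSOTf and Et3N would give the aromatic enol silane 4-(benzyloxy)-3-[(trimethylsilyl)oxy]benzofuran-6-yl 3,4,5-tris(benzyloxy)benzoate F4. Fluoride-promoted palladium-catalysed coupling of F4 with 6 (Pd(OAc)2, P(t-Bu)3, ZnF2, CsF, DMF, 80 °C) would give 7 directly after aqueous work-up.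

**Step 5.** The likely failure is that no enzyme turns over the large, poorly soluble ketone, or that C2 epimerises more slowly than the ketone is reduced, so that only a kinetic resolution results; delivery of hydride to the other face (cis alcohol) is also possible.

**Step 2.** The likely failure is sluggish etherification of the hydrogen-bonded peri phenol, with intermolecular transfer of the galloyl group or alkylation at C2 once the conditions are forced. The fallback introduces the benzyl ether before the ester is present. It sets out from 1 and returns at 5. Allyl bromide and K2CO3 in acetone would alkylate the acidic 6-OH of 1 to give 6-(allyloxy)-4-hydroxybenzofuran-3(2H)-one F5. BnBr and K2CO3 in DMF would then give 6-(allyloxy)-4-(benzyloxy)benzofuran-3(2H)-one F6. Deallylation with Pd(PPh3)4 and morpholine in THF would give 4-(benzyloxy)-6-hydroxybenzofuran-3(2H)-one F7, and acylation of F7 with 3 and Et3N would give 5.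

## Further compounds

F1 | step 4 | 4-formyl-3,5-dihydroxyphenyl 3,4,5-tris(benzyloxy)benzoate | O=Cc1c(O)cc(OC(=O)c2cc(OCc3ccccc3)c(OCc3ccccc3)c(OCc3ccccc3)c2)cc1O
F2 | step 4 | 3-(benzyloxy)-4-formyl-5-hydroxyphenyl 3,4,5-tris(benzyloxy)benzoate | O=Cc1c(O)cc(OC(=O)c2cc(OCc3ccccc3)c(OCc3ccccc3)c(OCc3ccccc3)c2)cc1OCc1ccccc1
F3 | step 4 | rac-5-(benzyloxy)-2-[3,4-bis(benzyloxy)phenyl]-3-nitro-2H-chromen-7-yl 3,4,5-tris(benzyloxy)benzoate | O=C(Oc1cc(OCc3ccccc3)c2C=C([N+](=O)[O-])C(c3ccc(OCc4ccccc4)c(OCc4ccccc4)c3)Oc2c1)c1cc(OCc2ccccc2)c(OCc2ccccc2)c(OCc2ccccc2)c1
F4 | step 3 | 4-(benzyloxy)-3-[(trimethylsilyl)oxy]benzofuran-6-yl 3,4,5-tris(benzyloxy)benzoate | O=C(Oc1cc(OCc3ccccc3)c2c(c1)occ2O[Si](C)(C)C)c1cc(OCc2ccccc2)c(OCc2ccccc2)c(OCc2ccccc2)c1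
F5 | step 2 | 6-(allyloxy)-4-hydroxybenzofuran-3(2H)-one | O=C1COc2cc(OCC=C)cc(O)c12
F6 | step 2 | 6-(allyloxy)-4-(benzyloxy)benzofuran-3(2H)-one | O=C1COc2cc(OCC=C)cc(OCc3ccccc3)c12
F7 | step 2 | 4-(benzyloxy)-6-hydroxybenzofuran-3(2H)-one | O=C1COc2cc(O)cc(OCc3ccccc3)c12
A1 | alternative 1 | 3-(benzyloxy)-5-[(4-methoxybenzyl)oxy]-2-(trimethylsilyl)phenyl trifluoromethanesulfonate | COc1ccc(COc2cc(OCc3ccccc3)c([Si](C)(C)C)c(OS(=O)(=O)C(F)(F)F)c2)cc1
A2 | alternative 1 | methyl (2R,3R)-2-(benzyloxy)-3-[3,4-bis(benzyloxy)phenyl]-3-hydroxypropanoate | O[C@H](c1ccc(OCc2ccccc2)c(OCc2ccccc2)c1)[C@@H](OCc1ccccc1)C(=O)OC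
A3 | alternative 1 | (2R,3R)-3,5-bis(benzyloxy)-2-[3,4-bis(benzyloxy)phenyl]-7-[(4-methoxybenzyl)oxy]chroman-4-one | COc1ccc(COc2cc(OCc3ccccc3)c3c(c2)O[C@H](c2ccc(OCc4ccccc4)c(OCc4ccccc4)c2)[C@@H](OCc2ccccc2)C3=O)cc1
A4 | alternative 2 | (S)-2-{(R)-[3-(benzyloxy)-5-(triisopropylsilyloxy)phenoxy][3,4-bis(benzyloxy)phenyl]methyl}oxirane | CC(C)[Si](C(C)C)(C(C)C)Oc1cc(OCc2ccccc2)cc(c1)O[C@H](c1ccc(OCc2ccccc2)c(OCc2ccccc2)c1)[C@@H]1CO1
A5 | alternative 2 | (2R,3S)-5-(benzyloxy)-2-[3,4-bis(benzyloxy)phenyl]-7-(triisopropylsilyloxy)chroman-3-ol | CC(C)[Si](C(C)C)(C(C)C)Oc1cc(OCc3ccccc3)c2c(c1)O[C@H](c1ccc(OCc3ccccc3)c(OCc3ccccc3)c1)[C@@H](O)C2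
A6 | alternative 3 | 3,5-dihydroxy-4-(hydroxymethyl)phenyl 3,4,5-tris(benzyloxy)benzoate | O=C(Oc1cc(O)c(CO)c(O)c1)c1cc(OCc2ccccc2)c(OCc2ccccc2)c(OCc2ccccc2)c1
A7 | alternative 3 | benzyl (E)-2-[3,4-bis(benzyloxy)phenyl]ethenyl carbonate | O=C(OCc1ccccc1)O/C=C/c1ccc(OCc2ccccc2)c(OCc2ccccc2)c1
A8 | alternative 3 | (2R,3S)-3-[(benzyloxycarbonyl)oxy]-2-[3,4-bis(benzyloxy)phenyl]-5-hydroxychroman-7-yl 3,4,5-tris(benzyloxy)benzoate | O=C(Oc1cc(O)c2c(c1)O[C@H](c1ccc(OCc3ccccc3)c(OCc3ccccc3)c1)[C@@H](OC(=O)OCc1ccccc1)C2)c1cc(OCc2ccccc2)c(OCc2ccccc2)c(OCc2ccccc2)c1
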